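## Structural features

The target is a diaryl ether, C24H30O7, made of two benzene rings joined through one oxygen; it has no stereocentre. Ring A is an olivetol-type resorcinol: C1 bears the pentyl chain, C3 and C5 bear free hydroxyl groups, and C6, flanked by C1 and C5, bears the ether oxygen. Ring B is a benzoic acid whose carboxyl-bearing carbon C1 lies between the aryloxy carbon C2 and the pentanoyl-bearing carbon C6, with a methoxy group at C4. The ether oxygen therefore sits between three ortho substituents (pentyl and hydroxyl on ring A, carboxyl on ring B), so the real difficulty is a late aryl–oxygen coupling, together with telling this oxygen apart from the two free phenols. Fragile points are: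
- the unprotected resorcinol, which is easily oxidised and halogenated;
- the 2-acylbenzoic acid, an electrophilic ketone next to a carboxyl that can ring-close to the hydroxyphthalide and dehydrate under acid;
- the 2'-hydroxy diaryl ether acid, which closes to a seven-membered depsidone-type lactone when the carboxyl is activated.

The oxygenation pattern of ring A is that of a triketide: C5 and C3 are carbonyl-derived, C1 is the carbonyl carbon that carries pentyl, and C6 carries only the ether oxygen. C6 can therefore start as the aryloxymethyl end and C1 as the hexanoyl carbonyl of an undecane-2,4,6-trione, so the C6–C1 bond and ring A arise by intramolecular aldol condensation and the hindered ether bond is reduced to an alkyl aryl ether made by SN2.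

## Logic of the disconnections

Ring A atoms keep their numbers in the open-chain precursors: C6 bears the ether oxygen, C5 and C3 are the oxygen-bearing carbons, C1 bears pentyl.

**13 back to 11 (through 12).** No skeletal bond is cut; the pentanoyl C=O is traced back to the internal alkyne of 11. A ketone on ring B would be a second electrophile for every enolate used to build ring A, whereas the alkyne ignores amide bases and hydroxide. The neighbouring carboxylate then delivers oxygen to the ring-bound alkyne carbon only, through enol lactone 12. The gain is a robust alkynyl acid that needs no protecting group. The demand is 5-exo-dig closure rather than 6-endo-dig, and opening of 12 by hydroxide without harm to the free resorcinol.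

**11 back to 10.** The C6–C1 bond of ring A is cut (retro-aldol, with water added back). Ring A disappears, the aryl–O–aryl bond becomes aryl–O–CH2, and the three ring A oxygens are differentiated from the start: two are ketones, one is the ether. The forward step must fold from C6 and not from the pentyl-side methylene. It must also offer the C6 carbanion no acyl electrophile five atoms away. For that reason the ring B carboxyl is carried as the free acid, which is a carboxylate under the basic conditions, and not as a methyl ester; an ester at that position would invite Claisen closure to a benzofuran-3-one.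

**10 back to 7 and 8 (through 9).** The C5–C4 bond is cut. C5 is the acyl carbon of the N-methoxy-N-methylamide in 7; C4 is the methyl terminus of 8, used as its 1,3-dianion 9. 8 supplies C4, C3, C2, C1 and the pentyl chain as one commercial piece. The forward step needs the second deprotonation of 8 at the methyl and not at the pentyl-side methylene, an acylation that stops at the ketone stage, and tolerance of the lithium carboxylate.

**7 back to 6.** Only the oxidation level changes, carboxyl from formyl. The aldehyde is the form in which this carbon can pass through the cross-coupling and the O-alkylation. An acid or ester ortho to the new alkyne would add to it under palladium and copper, and a carboxylate would compete with the phenoxide for the alkylating agent. The gain is that no ester is put on or taken off. The demand is an oxidant that spares the alkyne, the amide N–O bond and the electron-rich ring.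

**6 back to 4 and 5.** The bond between the ring B phenol oxygen and C6 is cut. The target's ether oxygen is thus the phenol oxygen of 4, and the bond is made by SN2 at a primary α-chloro amide, not by coupling at a triply flanked aryl carbon. 5 brings C6 and C5, with C5 already an acyl donor that cannot over-react. The forward step must not be followed by aldol closure of the new methylene onto the ortho formyl group.

**4 back to 2 and 3.** The aryl–alkynyl bond is cut (Sonogashira). 3 supplies all five carbons of the future pentanoyl group, and the bromide of 2 is activated by the ortho formyl group. The demand is tolerance of the free phenol and containment of a volatile alkyne.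

**2 back to 1.** The O–CH3 bond of the methoxy group ortho to the formyl group is cut. 1 is commercial, and only that ether can chelate a boron Lewis acid together with the carbonyl oxygen. The step is placed before the coupling because boron trihalides attack alkynes that lie ortho to a carbonyl group. The demand is ortho over para selectivity.

## Other disconnections considered

**Alternative 1:** The cut is on the ring B side of the ether oxygen (O–C2) and at the C1–carboxyl bond, which reduces ring B to an aryne.
- *Forward step.* CsF releases the aryne from the ortho-silylaryl triflate A2. The caesium phenoxide of the protected ring A phenol A1 adds to the aryne carbon remote from bromine. The aryl anion formed next to bromine is trapped by CO2 to give acid A3. No ring closes.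
- *In its favour.* Ring A comes from a preformed resorcinol, so the question of fold direction does not arise; on this point the plan is better than the chosen one. The aryne is indifferent to the three ortho substituents, so the hindered C–O bond should form at least as easily as by the SN2 reaction of the chosen plan. Two ring B bonds are made convergently in one operation.
- *Against it here.* The aryl anion waiting for CO2 carries an ortho bromine and can expel bromide to a second aryne. The phenoxide binds CO2 reversibly as a carbonate, and protonation of the anion gives the simple diaryl ether. A1 and A2 each need several steps with protecting groups. A3 is still far from the target: the bromide next to a free carboxyl must become the pentanoyl group, and two acetals must be cleaved with acid beside groups that cyclise under acid.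
- *Comparison.* On structure, both rings are bought as arenes here, whereas the chosen plan builds ring A from a chain. On mechanism, the uncertain point here is the lifetime of a destabilised aryl anion; in the chosen plan it is one regiochemical choice in an aldol addition. On step economy, this route is convergent but longer in total and needs two kinds of protecting group; the chosen plan is linear, seven steps, with none.

**Alternative 2:** The cut removes the C1–C2 and C5–C6 bonds of ring B, so ring B comes from the 6-aryloxy-4-methoxy-2-pyrone A4 (four ring carbons) and the ketal-masked ynoate A5 (two).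
- *Forward step.* Heating A4 with A5 gives a bridged lactone by [4+2] cycloaddition; loss of CO2 in a retro-[4+2] step closes ring B as benzoate A6.
- *In its favour.* All four ring B substituents are placed by one pericyclic step that is electronically matched: the nucleophilic C3 of the pyrone bonds to the β-carbon of the ynoate. The pentanoyl carbon enters at the ketone oxidation level, so no alkyne hydration and no 5-exo against 6-endo question arises; on this point the plan is better than the chosen one. No aryl–oxygen cross-coupling is needed, which makes it the equal of the chosen plan there.
- *Against it here.* 4-Alkoxy-2-pyrones are reluctant dienes, and the bonding terminus of A5 carries a fully substituted ketal carbon. The cycloaddition would need prolonged heating, which puts the ketal and the methoxymethyl ethers at risk. A4 needs phenol A1 plus a pyrone construction. A6 still needs cleavage of a doubly ortho-substituted methyl benzoate and of three acetal groups.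
- *Comparison.* On structure, this plan builds ring B and buys ring A, the reverse of the chosen plan. On mechanism, it replaces an ionic aldol of uncertain direction by a concerted step of predictable direction but high barrier. On step economy, it is longer: phenol, pyrone and ynoate are each multi-step, against seven linear steps from four catalogue chemicals.

**Alternative 3:** The cut is the same C6–C1 bond as in the chosen plan plus the C4–C5 bond. This leaves the aryloxymalonate A7 (C6 and C5) and the enone A8 (C1 to C4 with the pentyl chain).
- *Forward step.* NaOMe promotes Michael addition of the malonate carbon of A7 to the β-carbon of A8, then Claisen closure of the methyl ketone onto one malonate ester. The product is the cyclohexane-1,3-dione A9 as a mixture of diastereomers.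
- *In its favour.* The nucleophile is a doubly activated malonate carbon, so the direction of ring construction is not in doubt; on this point the plan is better than the chosen one. The annulation is the classical route to 5-alkylresorcinols. The ether bond comes from SN2 on a halomalonate, which makes it the equal of the chosen plan on the hindered C–O bond. The two stereocentres of A9 vanish on aromatisation, so the diastereomer mixture costs nothing.
- *Against it here.* A9 is not aromatic. It needs removal of the angular ester and a two-electron oxidation in the presence of the alkyne and an electron-rich ring B; the triketone avoids these steps because it is already at the resorcinol oxidation level. The malonate carbanion of A7 sits five atoms from the ring B methyl ester; under the same methoxide it can close to a benzofuran-3-one and lose a carbomethoxy group to the stable 3-hydroxybenzofuran-2-carboxylate. A7 also cannot be made at the aldehyde stage, for the analogous reason, so the ring B ester must be installed first and cleaved at the end.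
- *Comparison.* On structure, both plans build ring A on the ether oxygen and use the same ring B piece. On mechanism, both make C6 the nucleophile and C1 the electrophile; this plan buys certainty of direction at the price of a lower oxidation level. On step economy, it is longer by the esterification, ester cleavage, decarboxylation and oxidation steps.

Key step: step 6

Assumption: 1, 3, 5 and 8 are taken as catalogue chemicals, and 13 is drawn as the open keto acid although 2-acylbenzoic acids can equilibrate with the ring-closed hydroxyphthalide tautomer.

## Route

Step 1
Reactants: 1 2-bromo-4,6-dimethoxybenzaldehyde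
Product: 2 2-bromo-6-hydroxy-4-methoxybenzaldehyde
Conditions: BCl3 (1.2 equiv), CH2Cl2, −78 to 0 °C; then H2O
Reagents that add atoms: none
Why: Chelation-directed Lewis acid ether cleavage: boron binds the formyl oxygen and the adjacent methoxy oxygen in a six-membered chelate, so chloride removes only that methyl group while the para methoxy group and the C–Br bond stay. It is run before the coupling because BCl3 would attack an alkyne ortho to the carbonyl group.

Step 2
Reactants: 2 2-bromo-6-hydroxy-4-methoxybenzaldehyde; 3 pent-1-yne
Product: 4 2-hydroxy-4-methoxy-6-(pent-1-yn-1-yl)benzaldehyde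
Conditions: PdCl2(PPh3)2 (3 mol%), CuI (5 mol%), Et3N, THF, sealed tube, 55 °C
Reagents that add atoms: none
Why: Sonogashira coupling; the bromide ortho to the formyl group is activated for oxidative addition to zerovalent palladium and the free phenol is tolerated. The ring B carbonyl carbon is still an aldehyde, so no carboxyl oxygen can add to the new alkyne under palladium and copper.

Step 3
Reactants: 4 2-hydroxy-4-methoxy-6-(pent-1-yn-1-yl)benzaldehyde; 5 2-chloro-N-methoxy-N-methylacetamide
Product: 6 2-[2-formyl-5-methoxy-3-(pent-1-yn-1-yl)phenoxy]-N-methoxy-N-methylacetamide
Conditions: K2CO3 (1.5 equiv), NaI (10 mol%), MeCN, 50 °C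
Reagents that add atoms: none
Why: Williamson ether synthesis (SN2 at the primary α-chloro amide, with iodide catalysis); the phenoxide is the only nucleophile present. The amide methylene is too weakly acidic for carbonate, so the Rap–Stoermer-type aldol closure onto the ortho formyl group should not follow.

Step 4
Reactants: 6 2-[2-formyl-5-methoxy-3-(pent-1-yn-1-yl)phenoxy]-N-methoxy-N-methylacetamide
Product: 7 4-methoxy-2-{2-[methoxy(methyl)amino]-2-oxoethoxy}-6-(pent-1-yn-1-yl)benzoic acid
Conditions: NaClO2, NaH2PO4, 2-methylbut-2-ene (10 equiv), t-BuOH/THF/H2O, 0 °C to rt
Reagents that add atoms: sodium chlorite, [Na+].[O-]Cl=O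
Why: Pinnick oxidation: chlorous acid adds to the aldehyde and fragments to the acid and HOCl, which the alkene traps before it can chlorinate the dialkoxy ring or the alkyne. Peroxide oxidants are avoided because an ortho,para-dialkoxybenzaldehyde would undergo Dakin cleavage; the amide and alkyne are inert.

Step 5
Reactants: 7 4-methoxy-2-{2-[methoxy(methyl)amino]-2-oxoethoxy}-6-(pent-1-yn-1-yl)benzoic acid; 8 nonane-2,4-dione
Product: 10 4-methoxy-6-(pent-1-yn-1-yl)-2-[(2,4,6-trioxoundecyl)oxy]benzoic acid, via dilithium nonane-2,4-dione dianion 9 (not isolated)
Conditions: 8 (2.2 equiv), LiN(i-Pr)2 (4.4 equiv), THF, −78 to 0 °C; then lithium carboxylate of 7 (from 7 and LiN(i-Pr)2, 1.0 equiv, THF, −78 °C), −78 to −20 °C; 1 M HCl to pH 3, 0 °C; used crude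
Reagents that add atoms: none
Why: Claisen-type C-acylation of a β-diketone 1,3-dianion: the second deprotonation of 8 by the hindered amide base occurs at the methyl rather than the methylene terminus, and that carbon adds to the N-methoxy-N-methylamide of 7, whose lithium-chelated tetrahedral adduct holds until the acid quench and prevents over-addition. The ring B carboxyl is a lithium carboxylate, which neither reacts with the dianion nor offers the aryloxymethylene an ester for Dieckmann closure; the internal alkyne is inert at these temperatures.

Step 6
Reactants: 10 4-methoxy-6-(pent-1-yn-1-yl)-2-[(2,4,6-trioxoundecyl)oxy]benzoic acid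
Product: 11 2-(2,4-dihydroxy-6-pentylphenoxy)-4-methoxy-6-(pent-1-yn-1-yl)benzoic acid
Conditions: KOH (1 M aq., 6 equiv), THF/H2O, degassed, Ar, 0.03 M, rt (40 °C if slow); then 1 M HCl to pH 2, 0 °C
Reagents that add atoms: none
Why: In aqueous KOH 10 is present as the carboxylate and as enolates of its 1,3-dicarbonyl units; in equilibrium the aryloxymethyl carbon (C6 of ring A), acidified by the C5 carbonyl and by the inductive pull of the aryloxy oxygen, is deprotonated and adds to the hexanoyl carbonyl carbon (C1), forming the C6–C1 bond. The closure is a 6-(enolendo)-exo-trig aldol addition; the β-hydroxy ketone loses water by E1cB across C6–C1, and enolisation of the two remaining ketones (C5 and C3) aromatises the ring to the resorcinol, which makes the sequence irreversible. The closest known reaction type is the base-mediated cyclodehydration of 2,4,6-triketones to 5-substituted resorcinols, the laboratory counterpart of the polyketide aldol fold. No stereocentre is formed. The selectivity needed first is the direction of folding: the alternative, attack of the pentyl-side methylene on the C5 carbonyl, should be disfavoured because an α-aryloxy ketone is several pKa units more acidic than an α-alkyl ketone and because the desired adduct dehydrates through that same acidic C6–H. The second is aldol against Claisen: the ring B carboxyl is a carboxylate here and cannot act as an acylating agent toward the C6 carbanion, so no benzofuran-3-one can form, and the alkyne and methyl ether are inert to hydroxide. High dilution and exclusion of oxygen guard against intermolecular aldol reactions and oxidation of the electron-rich phenolate.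

Step 7
Reactants: 11 2-(2,4-dihydroxy-6-pentylphenoxy)-4-methoxy-6-(pent-1-yn-1-yl)benzoic acid
Product: 13 2-(2,4-dihydroxy-6-pentylphenoxy)-4-methoxy-6-pentanoylbenzoic acid, via (Z)-3-butylidenephthalide 12 (not isolated)
Conditions: DBU (1.5 equiv), MeCN, Ar, 80 °C; then LiOH (1 M aq., 5 equiv), THF, rt; 1 M HCl to pH 2, 0 °C
Reagents that add atoms: lithium hydroxide, [Li+].[OH-]
Why: Base-mediated 5-exo-dig anti addition of the carboxylate to the ring-bound alkyne carbon gives the (Z)-enol lactone 12; hydroxide then attacks the lactone carbonyl, and the enolate released tautomerises to the pentanoyl ketone (enol lactone hydrolysis). Any acyl transfer from 12 to the neighbouring ring A phenoxide would give a seven-membered aryl ester that the same hydroxide opens to 13.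

## Compound list

1 | 2-bromo-4,6-dimethoxybenzaldehyde | COc1cc(Br)c(C=O)c(OC)c1 | starting material
2 | 2-bromo-6-hydroxy-4-methoxybenzaldehyde | COc1cc(O)c(C=O)c(Br)c1 | intermediate
3 | pent-1-yne | CCCC#C | starting material
4 | 2-hydroxy-4-methoxy-6-(pent-1-yn-1-yl)benzaldehyde | CCCC#Cc1cc(OC)cc(O)c1C=O | intermediate
5 | 2-chloro-N-methoxy-N-methylacetamide | CON(C)C(=O)CCl | starting material
6 | 2-[2-formyl-5-methoxy-3-(pent-1-yn-1-yl)phenoxy]-N-methoxy-N-methylacetamide | CCCC#Cc1cc(OC)cc(OCC(=O)N(C)OC)c1C=O | intermediate
7 | 4-methoxy-2-{2-[methoxy(methyl)amino]-2-oxoethoxy}-6-(pent-1-yn-1-yl)benzoic acid | CCCC#Cc1cc(OC)cc(OCC(=O)N(C)OC)c1C(=O)O | intermediate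
8 | nonane-2,4-dione | CCCCCC(=O)CC(C)=O | starting material
9 | dilithium nona-1,3-diene-2,4-diolate (1,3-dianion of 8) | [Li+].[Li+].C=C([O-])C=C([O-])CCCCC | intermediate (not isolated)
10 | 4-methoxy-6-(pent-1-yn-1-yl)-2-[(2,4,6-trioxoundecyl)oxy]benzoic acid | CCCCCC(=O)CC(=O)CC(=O)COc1cc(OC)cc(C#CCCC)c1C(=O)O | intermediate
11 | 2-(2,4-dihydroxy-6-pentylphenoxy)-4-methoxy-6-(pent-1-yn-1-yl)benzoic acid | CCCCCc1cc(O)cc(O)c1Oc1cc(OC)cc(C#CCCC)c1C(=O)O | intermediate
12 | (3Z)-3-butylidene-7-(2,4-dihydroxy-6-pentylphenoxy)-5-methoxy-2-benzofuran-1(3H)-one | CCC/C=C1\OC(=O)c2c(Oc3c(CCCCC)cc(O)cc3O)cc(OC)cc12 | intermediate (not isolated)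
13 | 2-(2,4-dihydroxy-6-pentylphenoxy)-4-methoxy-6-pentanoylbenzoic acid | CCCCCc1cc(O)cc(O)c1Oc1cc(OC)cc(C(=O)CCCC)c1C(=O)O | target

## Step count and least certain steps

Total step count: 7. Longest linear sequence: 7 steps (1 to 13); 3, 5 and 8 enter as purchased pieces.

**Step 6 (key step).** What may go wrong: folding from the other end, that is, enolisation on the pentyl side and addition of that methylene to the more electrophilic C5 carbonyl, which would lead to an isomeric resorcinol. Hydroxide-induced retro-Claisen fragmentation of the triketone may also outrun cyclisation. Fallback (sets out from 4, returns at 11): ring A is brought in as a preformed resorcinol and the ether bond is made by copper catalysis.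
- Commercial olivetol is protected (MOMCl, i-Pr2NEt, CH2Cl2) as 1,3-bis(methoxymethoxy)-5-pentylbenzene F1.
- F1 is iodinated with N-iodosuccinimide in MeCN, para to one acetal oxygen and next to the pentyl chain, to give 2-iodo-1,5-bis(methoxymethoxy)-3-pentylbenzene F2.
- Ullmann-type coupling of phenol 4 with F2 (CuI, picolinic acid, K3PO4, DMSO, 90 °C) should give 2-[2,4-bis(methoxymethoxy)-6-pentylphenoxy]-4-methoxy-6-(pent-1-yn-1-yl)benzaldehyde F3.
- Chlorite oxidation as in step 4 leads to 2-[2,4-bis(methoxymethoxy)-6-pentylphenoxy]-4-methoxy-6-(pent-1-yn-1-yl)benzoic acid F4.
- HCl in MeOH at room temperature removes both acetals and returns 11.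

The fold direction is then no longer in question. The price is a slow coupling at a doubly ortho-flanked iodide with a chelating, electron-poor phenol, and four extra operations.

**Step 5.** What may go wrong: proton transfer in place of acylation (the dianion deprotonating the aryloxymethylene of 7), precipitation of the lithium carboxylate at −78 °C, or partial second deprotonation of 8 on the pentyl side, leading to a branched triketone. Fallback (sets out from 7, returns at 11): the carboxyl is masked as an ester too hindered for Claisen closure.
- 7 is converted with N,N-dimethylformamide di-tert-butyl acetal (toluene, 80 °C) into tert-butyl 4-methoxy-2-{2-[methoxy(methyl)amino]-2-oxoethoxy}-6-(pent-1-yn-1-yl)benzoate F5.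
- Acylation of 9 with F5 under the conditions of step 5, without the extra equivalent of base, gives tert-butyl 4-methoxy-6-(pent-1-yn-1-yl)-2-[(2,4,6-trioxoundecyl)oxy]benzoate F6.
- The KOH fold of step 6 gives tert-butyl 2-(2,4-dihydroxy-6-pentylphenoxy)-4-methoxy-6-(pent-1-yn-1-yl)benzoate F7. A tert-butyl benzoate between two ortho substituents should be neither saponified nor attacked by the C6 carbanion.
- CF3CO2H with Et3SiH as cation trap in CH2Cl2 at 0 °C releases 11.

**Step 7.** What may go wrong: competing 6-endo-dig closure to the isocoumarin, whose hydrolysis would give the isomeric benzyl ketone, and oxidative degradation of the unprotected resorcinolate in hot base. Fallback (sets out from 11, returns at 13): lactonisation is separated from hydrolysis, run under π-acid catalysis in place of base, and carried out on a protected ring A.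
- 11 is silylated (t-BuMe2SiCl, imidazole, DMF; the silyl ester is cleaved on aqueous citric acid work-up) to 2-{2,4-bis[(tert-butyldimethylsilyl)oxy]-6-pentylphenoxy}-4-methoxy-6-(pent-1-yn-1-yl)benzoic acid F8.
- AgNO3 (10 mol%, monovalent silver) in acetone at room temperature should close the enol lactone (3Z)-7-{2,4-bis[(tert-butyldimethylsilyl)oxy]-6-pentylphenoxy}-3-butylidene-5-methoxy-2-benzofuran-1(3H)-one F9, which can be freed from any six-membered isomer by chromatography.
- LiOH in aqueous THF then opens the lactone and removes both aryl silyl ethers to give 13.

**Step 2.** What may go wrong: stalling of the coupling because the chelating ortho-hydroxy aldehyde, as its phenoxide, ties up copper and palladium, so that oxidative dimerisation of the volatile alkyne takes over. Fallback (sets out from 2, returns at 6): steps 2 and 3 are exchanged. Alkylation of 2 with 5 (K2CO3, NaI, MeCN, 50 °C) gives 2-(3-bromo-2-formyl-5-methoxyphenoxy)-N-methoxy-N-methylacetamide F10. Sonogashira coupling of F10 with 3, now without a free phenol, gives 6 directly.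

## Further compounds

F1 | step 6 | 1,3-bis(methoxymethoxy)-5-pentylbenzene | CCCCCc1cc(OCOC)cc(OCOC)c1
F2 | step 6 | 2-iodo-1,5-bis(methoxymethoxy)-3-pentylbenzene | CCCCCc1cc(OCOC)cc(OCOC)c1I
F3 | step 6 | 2-[2,4-bis(methoxymethoxy)-6-pentylphenoxy]-4-methoxy-6-(pent-1-yn-1-yl)benzaldehyde | CCCCCc1cc(OCOC)cc(OCOC)c1Oc1cc(OC)cc(C#CCCC)c1C=O
F4 | step 6 | 2-[2,4-bis(methoxymethoxy)-6-pentylphenoxy]-4-methoxy-6-(pent-1-yn-1-yl)benzoic acid | CCCCCc1cc(OCOC)cc(OCOC)c1Oc1cc(OC)cc(C#CCCC)c1C(=O)O
F5 | step 5 | tert-butyl 4-methoxy-2-{2-[methoxy(methyl)amino]-2-oxoethoxy}-6-(pent-1-yn-1-yl)benzoate | CCCC#Cc1cc(OC)cc(OCC(=O)N(C)OC)c1C(=O)OC(C)(C)C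
F6 | step 5 | tert-butyl 4-methoxy-6-(pent-1-yn-1-yl)-2-[(2,4,6-trioxoundecyl)oxy]benzoate | CCCCCC(=O)CC(=O)CC(=O)COc1cc(OC)cc(C#CCCC)c1C(=O)OC(C)(C)C
F7 | step 5 | tert-butyl 2-(2,4-dihydroxy-6-pentylphenoxy)-4-methoxy-6-(pent-1-yn-1-yl)benzoate | CCCCCc1cc(O)cc(O)c1Oc1cc(OC)cc(C#CCCC)c1C(=O)OC(C)(C)C
F8 | step 7 | 2-{2,4-bis[(tert-butyldimethylsilyl)oxy]-6-pentylphenoxy}-4-methoxy-6-(pent-1-yn-1-yl)benzoic acid | CCCCCc1cc(O[Si](C)(C)C(C)(C)C)cc(O[Si](C)(C)C(C)(C)C)c1Oc1cc(OC)cc(C#CCCC)c1C(=O)O
F9 | step 7 | (3Z)-7-{2,4-bis[(tert-butyldimethylsilyl)oxy]-6-pentylphenoxy}-3-butylidene-5-methoxy-2-benzofuran-1(3H)-one | CCC/C=C1\OC(=O)c2c(Oc3c(CCCCC)cc(O[Si](C)(C)C(C)(C)C)cc3O[Si](C)(C)C(C)(C)C)cc(OC)cc12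
F10 | step 2 | 2-(3-bromo-2-formyl-5-methoxyphenoxy)-N-methoxy-N-methylacetamide | COc1cc(Br)c(C=O)c(OCC(=O)N(C)OC)c1
A1 | alternative 1 | 2,4-bis(methoxymethoxy)-6-pentylphenol | CCCCCc1cc(OCOC)cc(OCOC)c1O
A2 | alternative 1 | 2-bromo-4-methoxy-6-(trimethylsilyl)phenyl trifluoromethanesulfonate | COc1cc(Br)c(OS(=O)(=O)C(F)(F)F)c([Si](C)(C)C)c1
A3 | alternative 1 | 2-[2,4-bis(methoxymethoxy)-6-pentylphenoxy]-6-bromo-4-methoxybenzoic acid | CCCCCc1cc(OCOC)cc(OCOC)c1Oc1cc(OC)cc(Br)c1C(=O)O
A4 | alternative 2 | 6-[2,4-bis(methoxymethoxy)-6-pentylphenoxy]-4-methoxy-2H-pyran-2-one | COc1cc(Oc2c(CCCCC)cc(OCOC)cc2OCOC)oc(=O)c1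
A5 | alternative 2 | methyl 4,4-dimethoxyoct-2-ynoate | COC(=O)C#CC(OC)(OC)CCCC
A6 | alternative 2 | methyl 2-[2,4-bis(methoxymethoxy)-6-pentylphenoxy]-6-(1,1-dimethoxypentyl)-4-methoxybenzoate | CCCCCc1cc(OCOC)cc(OCOC)c1Oc1cc(OC)cc(C(OC)(OC)CCCC)c1C(=O)OC
A7 | alternative 3 | dimethyl 2-[5-methoxy-2-(methoxycarbonyl)-3-(pent-1-yn-1-yl)phenoxy]propanedioate | CCCC#Cc1cc(OC)cc(OC(C(=O)OC)C(=O)OC)c1C(=O)OC
A8 | alternative 3 | (3E)-non-3-en-2-one | CCCCC/C=C/C(C)=O
A9 | alternative 3 | methyl 1-[5-methoxy-2-(methoxycarbonyl)-3-(pent-1-yn-1-yl)phenoxy]-2,4-dioxo-6-pentylcyclohexane-1-carboxylate (mixture of diastereomers) | COC(=O)C1(Oc2cc(OC)cc(C#CCCC)c2C(=O)OC)C(CCCCC)CC(=O)CC1=O
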